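Eudesmane numbering is used for the terpene part: ring A is C1–C2–C3–C4–C5–C10, ring B is C5–C6–C7–C8–C9–C10, C11 is the carbinol carbon on C7, and the angular methyl sits on C10. "Syn" and "anti" mean on the same or the opposite face of the decalin as the C10 methyl. "Benzylic carbon" is the CH between C1, the arene and the isobutyl group.

## Analysis of the target

The target joins a 3,5-diformylphloroglucinol to a eudesmane-type trans-decalin through a benzylic methine that also carries an isobutyl group. The decalin has the quaternary C10 with its angular methyl, an axial tertiary hydroxyl at C4, a 2-hydroxypropan-2-yl group at C7 and the side chain at C1. There are six stereocentres: C1 (R), C4 (R), C5 (S), C7 (S), C10 (R) and the benzylic carbon (R). The C1 side chain, the C4 hydroxyl and the C7 group all lie syn to the C10 methyl and H5 is anti, so the C1 and C7 substituents are equatorial and the C4 hydroxyl is 1,3-diaxial to the methyl. The sensitive groups are two tertiary alcohols that ionise or dehydrate under protic and Lewis acids (the axial C4 one most easily), two aryl aldehydes, and an electron-rich phloroglucinol whose benzylic position ionises readily. The synthesis is hard because of the quaternary C10 next to the C1 stereocentre, the axial C4 hydroxyl on the hindered face, the benzylic stereocentre outside the rings, and the clash between classical arene formylation and the carbinols. The plan rests on the fact that C7 bears the C11 carbinol directly next to C6. A temporary C6–C11 bond turns C6, C7 and C11 into the gem-dimethylcyclopropane of carone, which is available from (S)-carvone with the C7 configuration of the target; that ring blocks one face and one enolisation direction of the ketone while C10 and ring A are built, and acid later opens it to the C11 carbinol.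

## Retrosynthetic reasoning

**31 to 30.** The three phenolic O–CH3 bonds are cut last. Methyl ethers are the phenol protection that survives the organometallic steps before it. They must be removed by a sulfur nucleophile under basic conditions, because any acid strong enough to cleave them would ionise the two carbinols.

**30 to 28 to 27.** The two aryl–CHO bonds are cut next. Lewis-acid formylation is excluded by the tertiary alcohols, so each formyl carbon is traced back to an aryllithium and each aryllithium to an aryl bromide. The forward sequence must functionalise both remaining ring positions of 27, each of which is flanked by two methoxy groups.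

**27 to 26 to 21 + 22.** Both bonds at the benzylic carbon are cut: aryl–C and C–CH2. This is the only stereocentre outside the rings and it sits next to C1. Building it from the aldehyde carbon of 21 through an ortho-quinone methide (25) lets C1 control it and lets the arene be bought as 22. The forward step needs ortho-selective attack of the phenoxide 23, elimination, and conjugate delivery of the isobutyl group anti to C10.

**21 to 20 to 19.** This is only an adjustment of the oxidation level of the carbon on C1, from ester through primary alcohol to aldehyde.

**19 to 18 to 17.** The C4–O bond is cut. An axial hydroxyl syn to the angular methyl is what anti addition to a C3=C4 alkene delivers when the electrophile takes the open face anti to the methyl. The halogen at C3 in 18 is then removed by a radical chain.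

**17 to 14 to 13.** The C5–H bond is cut and the C3 oxygen is put back. The enone of 13 provides both the trans ring fusion (hydrogen delivered to C5 on the face anti to the methyl from a diazene placed there by inversion of the alcohol 14) and the alkene position needed for C4.

**13 to 12.** The C6–C11 bond is re-formed. The C11 carbinol of 13 is the product of acid opening of a cyclopropane conjugated to the enone, so the carbinol costs no separate step.

**12 to 4 + 9 (key).** C10–C1 and C4=C5 are cut. This disconnection was chosen because it makes the quaternary C10, the C1 stereocentre and ring A in one operation from a ketone, carone 4, that can enolise in only one direction and has one open face.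

**4 to 3 to 2 to 1, and 9 to 7 + 8 (7 from 5 via 6).** The cyclopropyl ketone 4 comes from the chiral-pool enone 1 by conjugate reduction, hydrobromination and ring closure. The acceptor 9 comes from a stabilised ylide 7 and the aldehyde 8.

## Alternatives that were turned down

**Alternative 1:** This cuts both bonds at the benzylic carbon and treats the terpene aldehyde A2, the arene and the isobutyl group as three components. In the forward step the magnesium phenoxide attacks A2 through its ortho carbon, the adduct collapses to the ortho-quinone methide, and an isobutyl nucleophile adds to give A1.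
- For it: it is convergent, uses a commercial arene, and sets the benzylic centre under allylic strain from C1.
- Against it: it does not say how A2, with five stereocentres, the quaternary C10 and the axial C4 hydroxyl, is made, and that is the harder half of the problem. A hindered aldehyde, possible hydride transfer from the branched organomagnesium reagent and single-centre facial control also make it a fragile centrepiece.
- Comparison: on the end game it is equal, because the chosen route uses the same coupling as its step 14 (A1 is 26 and A2 is 21). The chosen strategy adds what this one lacks, a stereocontrolled chiral-pool route to the decalin.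

**Alternative 2:** This cuts C4–C5 and C9–C10, so both rings come from the acyclic keto vinylsilane A4. In the forward step a Lewis acid activates the methyl ketone, the trisubstituted alkene and then the vinylsilane attack, and loss of silicon gives the trans-decalin A3.
- For it: one step forms both rings and sets C4, C5 and C10, with the axial C4 hydroxyl arising directly from the initiating ketone. On this point it is stronger than the chosen route, which spends steps 8 to 11 on C4 and C5.
- Against it: A4 needs two remote stereocentres (C1 and C7), an (E)-trisubstituted alkene and a (Z)-vinylsilane, all made by asymmetric synthesis in a long linear sequence. Ketone-initiated cyclisations compete with ene and Prins pathways, and the face of the ketone that is attacked (C4 epimers) is less secure than with epoxide or acetal initiators. A3 still needs the C7 ester turned into the carbinol, the C8=C9 alkene reduced and the benzyl ether converted into the aldehyde.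
- Comparison: the chosen route takes C7 from carvone, gets the C11 carbinol without extra steps, and fixes C4 and C5 by well-understood rigid-ring reactions, at the price of more steps on ring A.

**Alternative 3:** This cuts three bonds of the arene itself. Heating the siloxyalkyne A6 with the cyclobutenone A7 gives, by ketene–alkyne cycloaddition, ring opening and electrocyclisation, the differentially protected resorcinol A5.
- For it: the arene regiochemistry is certain, the three oxygens are differentiated, the conditions are neutral, and no ortho-selectivity problem arises. On these points it is stronger than the chosen route.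
- Against it: A6 must already contain the whole terpene and the benzylic stereocentre, set at a propargylic carbon before the ring exists, and an ynol silyl ether has to be made on a hindered position. A5 still needs two formylations and removal of an ethyl ether, a triisopropylsilyl ether and two triethylsilyl ethers. The strategy also builds an arene that can be bought.
- Comparison: the chosen route takes the arene from a commercial phenol in one step and uses C1 to set the benzylic centre in that same step.

Key step: step 6

Assumption: C3 of carone 4 (the future C10) is epimerisable under the ring-closure conditions and becomes planar on enolisation in step 6, so 2 and 4 may be used as epimer mixtures at this centre; 4 is drawn as its (1R,3R,6S) epimer.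

## Route

Step 1
Reactants: 1 (S)-(+)-carvone
Product: 2 (2S,5S)-dihydrocarvone
Conditions: Zn, KOH, EtOH–H2O, reflux
Reagents that add atoms: none
Why: Dissolving-metal conjugate reduction of the enone; the isopropenyl group and the C5 stereocentre are untouched, and the configuration of the new α-methyl centre is of no consequence.

Step 2
Reactants: 2 (2S,5S)-dihydrocarvone
Product: 3 (2S,5S)-5-(2-bromopropan-2-yl)-2-methylcyclohexan-1-one
Conditions: HBr (33% in AcOH), 0 °C
Reagents that add atoms: hydrogen bromide (Br)
Why: Markovnikov hydrobromination of the 1,1-disubstituted alkene through the tertiary cation; the ketone is inert under these conditions.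

Step 3
Reactants: 3 (2S,5S)-5-(2-bromopropan-2-yl)-2-methylcyclohexan-1-one
Product: 4 carone
Conditions: KOH, EtOH, 0 °C → rt
Reagents that add atoms: none
Why: Intramolecular enolate alkylation (3-exo-tet, a 1,3-elimination of HBr): the methylene enolate displaces the tertiary bromide and the cyclopropane is necessarily cis-fused, so the carvone stereocentre fixes both ring-fusion carbons.

Step 4
Reactants: 5 1-bromobutan-2-one
Product: 7 1-(triphenyl-λ5-phosphanylidene)butan-2-one, via (2-oxobutyl)triphenylphosphonium bromide 6 (not isolated)
Conditions: PPh3, CH2Cl2, rt; then 2 M aq. NaOH, rt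
Reagents that add atoms: triphenylphosphine (c1ccc(cc1)P(c1ccccc1)c1ccccc1)
Why: SN2 displacement of the α-bromo ketone by the phosphine and deprotonation of the salt give the stabilised acyl ylide.

Step 5
Reactants: 7 1-(triphenyl-λ5-phosphanylidene)butan-2-one, 8 methyl glyoxylate
Product: 9 methyl (E)-4-oxohex-2-enoate
Conditions: 8 (freshly distilled), CH2Cl2, 0 °C → rt
Reagents that add atoms: none
Why: Wittig olefination; the stabilised ylide reacts only with the aldehyde and gives the (E)-alkene.

Step 6
Reactants: 4 carone, 9 methyl (E)-4-oxohex-2-enoate
Product: 12 methyl 1,1,3a,7-tetramethyl-6-oxo-1a,2,3,3a,4,5,6,7b-octahydro-1H-cyclopropa[a]naphthalene-4-carboxylate (ester syn to the C10 methyl; cyclopropane syn to the C10 methyl), via Michael adduct 10 (not isolated), via ketol 11 (not isolated)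
Conditions: NaOMe (0.3 equiv), MeOH, slow addition of 9 at −10 °C, then rt → 40 °C
Reagents that add atoms: none
Why: NaOMe can enolise 4 only toward C10, because the other α-carbon is a cyclopropane carbon, and this enolate adds to 9 at the ester-bearing carbon (β to the ketone, the stronger activating group), forming C10–C1 and giving 10. The ethyl ketone of 10 then enolises toward its methylene and closes ring A by a 6-(enolendo)-exo-trig aldol addition onto the ring ketone C5 (11), and E1cB dehydration, driven by conjugation with the cyclopropane, gives the C4=C5 enone 12. The closest known reactions are the Robinson annulations of carone with ethyl vinyl ketone and of 2-methylcyclohexanone enolates with (E)-pent-3-en-2-one. C10 is set by the cyclopropane: its endo methyl group covers one face of the enolate, so the acceptor bonds anti to C11 and the C10 methyl ends syn to the three-membered ring. C1 is set by the topicity of the Michael step: in the sodium-bridged transition state the enone chain lies over the ring and the ester points to the C10 methyl side, which places the ester syn to the angular methyl, as the vicinal substituent ends up in the pentenone precedent. This centre is afterwards α only to the ester, so base amount, temperature and time are kept low to avoid epimerisation, and the step does not rely on equilibration. The step also needs Michael regioselectivity (secured by the ketone), aldol instead of Claisen closure onto the ester (secured by methanol at or below 40 °C) and suppression of acceptor self-condensation (secured by slow addition of 9).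

Step 7
Reactants: 12 tricyclic cyclopropyl enone ester
Product: 13 methyl 6-(2-hydroxypropan-2-yl)-4,8a-dimethyl-3-oxo-1,2,3,5,6,7,8,8a-octahydronaphthalene-1-carboxylate (ester and C7 group syn to the C10 methyl)
Conditions: 1 M aq. H2SO4–THF, rt → 40 °C
Reagents that add atoms: water (O)
Why: Homoconjugate opening of the cyclopropyl enone: O-protonation and cleavage of the C6–C11 bond release ring strain and give the tertiary C11 cation, which water captures, and the dienol returns to the C4=C5 enone. C7 is not touched, so its configuration from carvone is kept.

Step 8
Reactants: 13 carbinol enone ester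
Product: 14 methyl 3-hydroxy-6-(2-hydroxypropan-2-yl)-4,8a-dimethyl-1,2,3,5,6,7,8,8a-octahydronaphthalene-1-carboxylate (C3 hydroxyl syn to the C10 methyl)
Conditions: NaBH4, CeCl3·7H2O, MeOH, −20 °C
Reagents that add atoms: none
Why: Luche 1,2-reduction of the enone; the ester is not reduced. Hydride attacks axially from the face anti to the angular methyl, so the pseudo-equatorial alcohol syn to the methyl should predominate, as with 4-en-3-one steroids.

Step 9
Reactants: 14 allylic alcohol
Product: 17 methyl 6-(2-hydroxypropan-2-yl)-4,8a-dimethyl-1,2,4a,5,6,7,8,8a-octahydronaphthalene-1-carboxylate (C3=C4 alkene; H5 anti to the C10 methyl), via allylic sulfonylhydrazine 15 (not isolated), via allylic diazene 16 (not isolated)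
Conditions: 2-nitrobenzenesulfonylhydrazide, PPh3, DEAD, N-methylmorpholine, −30 °C → rt
Reagents that add atoms: none
Why: Reductive 1,3-transposition of an allylic alcohol: Mitsunobu displacement with inversion places nitrogen at C3 anti to the angular methyl (15), loss of the sulfinic acid gives the diazene 16, and its retro-ene loss of N2 delivers hydrogen to C5 on that same face. This sets the trans ring fusion and moves the alkene to C3=C4; the tertiary carbinol does not react under Mitsunobu conditions.

Step 10
Reactants: 17 trans-fused alkene ester
Product: 18 methyl 3-bromo-4-hydroxy-6-(2-hydroxypropan-2-yl)-4,8a-dimethyldecahydronaphthalene-1-carboxylate (C3 bromine axial and anti; C4 hydroxyl axial and syn to the C10 methyl)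
Conditions: N-bromosuccinimide, acetone–H2O, 0 °C, dark
Reagents that add atoms: N-bromosuccinimide (O=C1CCC(=O)N1Br), water (O)
Why: Bromohydrin formation: the bromonium ion forms on the face anti to the angular methyl and water opens it at the tertiary C4 in the trans-diaxial (Fürst–Plattner) mode. Markovnikov and diaxial preferences agree and place the hydroxyl axial and syn to the methyl.

Step 11
Reactants: 18 bromohydrin
Product: 19 methyl 4-hydroxy-6-(2-hydroxypropan-2-yl)-4,8a-dimethyldecahydronaphthalene-1-carboxylate (ester, C4 hydroxyl and C7 group syn to the C10 methyl)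
Conditions: Bu3SnH, AIBN (cat.), toluene, 80 °C
Reagents that add atoms: none
Why: Radical chain dehalogenation of the secondary bromide; the neutral conditions avoid epoxide formation from the diaxial bromohydrin and leave C4 untouched.

Step 12
Reactants: 19 diol ester
Product: 20 4-(hydroxymethyl)-7-(2-hydroxypropan-2-yl)-1,4a-dimethyldecahydronaphthalen-1-ol (triol; configuration as in 19)
Conditions: LiAlH4, THF, 0 °C → rt
Reagents that add atoms: none
Why: Hydride reduction of the ester to the primary alcohol; the tertiary alcohols are carried as alkoxides.

Step 13
Reactants: 20 triol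
Product: 21 4-hydroxy-6-(2-hydroxypropan-2-yl)-4,8a-dimethyldecahydronaphthalene-1-carbaldehyde (formyl group equatorial and syn to the C10 methyl)
Conditions: Dess–Martin periodinane, CH2Cl2, 0 °C → rt
Reagents that add atoms: none
Why: Selective oxidation of the only oxidisable (primary) alcohol under mild conditions that should not epimerise C1.

Step 14
Reactants: 21 diol aldehyde, 22 3,5-dimethoxyphenol
Product: 26 2-{(1R)-1-[(1R,4R,4aS,6S,8aR)-4-hydroxy-6-(2-hydroxypropan-2-yl)-4,8a-dimethyldecahydronaphthalen-1-yl]-3-methylbutyl}-3,5-dimethoxyphenol, via bromomagnesium 3,5-dimethoxyphenoxide 23 (not isolated), via ortho-hydroxybenzylic alcohol 24 (not isolated), via ortho-quinone methide 25 (not isolated)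
Conditions: 22, EtMgBr (1.05 equiv), Et2O, 0 °C; solvent changed to toluene; 21, rt; then iBuMgBr (6 equiv), Et2O–toluene, 0 → 40 °C; aq. NH4Cl
Reagents that add atoms: isobutylmagnesium bromide (CC(C)C[Mg]Br)
Why: The magnesium phenoxide 23 delivers its ortho carbon to the aldehyde through a six-membered magnesium chelate (ortho-selective hydroxyalkylation of magnesium phenoxides); the excess Grignard reagent deprotonates 24 and triggers loss of the benzylic oxygen to give the ortho-quinone methide 25, to which the isobutyl group adds 1,4 with rearomatisation. Allylic 1,3-strain holds the C1–H bond in the plane of the methide, so the quaternary C10 covers one face and the nucleophile enters from the face of the C2 methylene, which for this C1 configuration gives the (R) benzylic centre. The two tertiary alcohols are carried as magnesium alkoxides.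

Step 15
Reactants: 26 2-alkyl-3,5-dimethoxyphenol
Product: 27 trimethyl ether of 26 (2-alkyl-1,3,5-trimethoxybenzene)
Conditions: MeI, K2CO3, acetone, reflux
Reagents that add atoms: iodomethane (CI)
Why: Williamson etherification of the phenol; carbonate does not deprotonate the tertiary alcohols, so only the phenol is methylated.

Step 16
Reactants: 27 2-alkyl-1,3,5-trimethoxybenzene
Product: 28 2-alkyl-4,6-dibromo-1,3,5-trimethoxybenzene
Conditions: N-bromosuccinimide (2.1 equiv), MeCN, 0 °C
Reagents that add atoms: N-bromosuccinimide (O=C1CCC(=O)N1Br)
Why: Electrophilic aromatic bromination at the two remaining ring positions, each activated by two ortho methoxy groups; the conditions are neutral and spare the carbinols.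

Step 17
Reactants: 28 dibromide
Product: 30 2-alkyl-4,6-diformyl-1,3,5-trimethoxybenzene (5-alkyl-2,4,6-trimethoxybenzene-1,3-dicarbaldehyde), via dilithiated arene 29 (not isolated)
Conditions: n-BuLi (2.1 equiv), THF, −78 °C; t-BuLi (4.4 equiv), −78 °C; DMF (excess), −78 → 0 °C; aq. NH4Cl
Reagents that add atoms: N,N-dimethylformamide (CN(C)C=O)
Why: After deprotonation of the two carbinols, double bromine–lithium exchange gives the dilithio arene, each carbanion being stabilised by two flanking methoxy groups, and DMF formylates both positions; the tetrahedral adducts survive until work-up. This basic sequence replaces Lewis-acid formylation, which the tertiary alcohols would not survive.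

Step 18
Reactants: 30 trimethoxy dialdehyde
Product: 31 target compound
Conditions: NaSEt (excess), DMF, 130 °C; then dilute aq. HCl, 0 °C
Reagents that add atoms: none
Why: SN2 demethylation of the aryl methyl ethers by thiolate; every methoxy group is ortho or para to a formyl group, which makes the phenoxide a good leaving group. The basic, non-ionising conditions leave both tertiary alcohols and the stereocentres untouched.

## Compound list

1 | (S)-(+)-carvone, (5S)-2-methyl-5-(prop-1-en-2-yl)cyclohex-2-en-1-one | CC1=CC[C@@H](CC1=O)C(C)=C | starting material
2 | (2S,5S)-dihydrocarvone, (2S,5S)-2-methyl-5-(prop-1-en-2-yl)cyclohexan-1-one | C[C@H]1CC[C@@H](CC1=O)C(C)=C | intermediate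
3 | (2S,5S)-5-(2-bromopropan-2-yl)-2-methylcyclohexan-1-one | C[C@H]1CC[C@@H](CC1=O)C(C)(C)Br | intermediate
4 | carone, (1R,3R,6S)-3,7,7-trimethylbicyclo[4.1.0]heptan-2-one | O=C1[C@@H]2[C@@H](C2(C)C)CC[C@H]1C | intermediate
5 | 1-bromobutan-2-one | CCC(=O)CBr | starting material
6 | (2-oxobutyl)triphenylphosphonium bromide | CCC(=O)C[P+](c1ccccc1)(c1ccccc1)c1ccccc1.[Br-] | intermediate
7 | 1-(triphenyl-λ5-phosphanylidene)butan-2-one | CCC(=O)C=P(c1ccccc1)(c1ccccc1)c1ccccc1 | intermediate
8 | methyl glyoxylate (methyl 2-oxoacetate) | COC(=O)C=O | starting material
9 | methyl (E)-4-oxohex-2-enoate | CCC(=O)/C=C/C(=O)OC | intermediate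
10 | Michael adduct, methyl 4-oxo-2-(3,7,7-trimethyl-2-oxobicyclo[4.1.0]heptan-3-yl)hexanoate (new C10–C1 bond anti to the cyclopropane; C1 as in 12) | COC(=O)[C@@H](CC(=O)CC)[C@@]1(C)CC[C@H]2[C@@H](C1=O)C2(C)C | intermediate
11 | ketol, aldol adduct with the C4–C5 bond formed and a hydroxyl on C5 (C4 and C5 not controlled, both lost on dehydration) | COC(=O)[C@H]1CC(=O)C(C)C2(O)[C@@H]3[C@@H](C3(C)C)CC[C@]12C | intermediate
12 | methyl 1,1,3a,7-tetramethyl-6-oxo-1a,2,3,3a,4,5,6,7b-octahydro-1H-cyclopropa[a]naphthalene-4-carboxylate (ester and cyclopropane syn to the C10 methyl) | COC(=O)[C@H]1CC(=O)C(C)=C2[C@@H]3[C@@H](C3(C)C)CC[C@]12C | intermediate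
13 | methyl 6-(2-hydroxypropan-2-yl)-4,8a-dimethyl-3-oxo-1,2,3,5,6,7,8,8a-octahydronaphthalene-1-carboxylate (ester and C7 group syn to the C10 methyl) | COC(=O)[C@H]1CC(=O)C(C)=C2C[C@@H](C(C)(C)O)CC[C@]12C | intermediate
14 | methyl 3-hydroxy-6-(2-hydroxypropan-2-yl)-4,8a-dimethyl-1,2,3,5,6,7,8,8a-octahydronaphthalene-1-carboxylate (C3 hydroxyl syn to the C10 methyl) | COC(=O)[C@H]1C[C@@H](O)C(C)=C2C[C@@H](C(C)(C)O)CC[C@]12C | intermediate
15 | allylic sulfonylhydrazine, 14 with N-amino-N-(2-nitrobenzenesulfonyl)amino in place of the C3 hydroxyl, nitrogen anti to the C10 methyl | COC(=O)[C@H]1C[C@H](N(N)S(=O)(=O)c3ccccc3[N+](=O)[O-])C(C)=C2C[C@@H](C(C)(C)O)CC[C@]12C | intermediate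
16 | allylic diazene, 14 with HN=N in place of the C3 hydroxyl, nitrogen anti to the C10 methyl | COC(=O)[C@H]1C[C@H](N=N)C(C)=C2C[C@@H](C(C)(C)O)CC[C@]12C | intermediate
17 | methyl 6-(2-hydroxypropan-2-yl)-4,8a-dimethyl-1,2,4a,5,6,7,8,8a-octahydronaphthalene-1-carboxylate (C3=C4 alkene; trans-fused, H5 anti to the C10 methyl) | COC(=O)[C@H]1CC=C(C)[C@H]2C[C@@H](C(C)(C)O)CC[C@]12C | intermediate
18 | methyl 3-bromo-4-hydroxy-6-(2-hydroxypropan-2-yl)-4,8a-dimethyldecahydronaphthalene-1-carboxylate (bromine axial, anti; C4 hydroxyl axial, syn) | COC(=O)[C@H]1C[C@H](Br)[C@@](C)(O)[C@H]2C[C@@H](C(C)(C)O)CC[C@]12C | intermediate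
19 | methyl 4-hydroxy-6-(2-hydroxypropan-2-yl)-4,8a-dimethyldecahydronaphthalene-1-carboxylate (ester, C4 hydroxyl and C7 group syn to the C10 methyl; trans-fused) | COC(=O)[C@H]1CC[C@@](C)(O)[C@H]2C[C@@H](C(C)(C)O)CC[C@]12C | intermediate
20 | 4-(hydroxymethyl)-7-(2-hydroxypropan-2-yl)-1,4a-dimethyldecahydronaphthalen-1-ol (configuration as in 19) | OC[C@H]1CC[C@@](C)(O)[C@H]2C[C@@H](C(C)(C)O)CC[C@]12C | intermediate
21 | 4-hydroxy-6-(2-hydroxypropan-2-yl)-4,8a-dimethyldecahydronaphthalene-1-carbaldehyde (configuration as in 19) | O=C[C@H]1CC[C@@](C)(O)[C@H]2C[C@@H](C(C)(C)O)CC[C@]12C | intermediate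
22 | 3,5-dimethoxyphenol | COc1cc(O)cc(OC)c1 | starting material
23 | bromomagnesium 3,5-dimethoxyphenoxide | COc1cc(O[Mg]Br)cc(OC)c1 | intermediate
24 | ortho-hydroxybenzylic alcohol, 2-[hydroxy(decalinyl)methyl]-3,5-dimethoxyphenol, present as its magnesium salt and drawn neutral (carbinol centre not controlled) | OC(c1c(O)cc(OC)cc1OC)[C@H]1CC[C@@](C)(O)[C@H]2C[C@@H](C(C)(C)O)CC[C@]12C | intermediate
25 | ortho-quinone methide, 6-(decalinylmethylidene)-3,5-dimethoxycyclohexa-2,4-dien-1-one, drawn neutral (methide geometry not defined) | O=C1C=C(OC)C=C(OC)C1=C[C@H]2CC[C@@](C)(O)[C@H]3C[C@@H](C(C)(C)O)CC[C@]23C | intermediate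
26 | 2-{(1R)-1-[(1R,4R,4aS,6S,8aR)-4-hydroxy-6-(2-hydroxypropan-2-yl)-4,8a-dimethyldecahydronaphthalen-1-yl]-3-methylbutyl}-3,5-dimethoxyphenol | CC(C)C[C@@H](c1c(O)cc(OC)cc1OC)[C@H]1CC[C@@](C)(O)[C@H]2C[C@@H](C(C)(C)O)CC[C@]12C | intermediate
27 | trimethyl ether of 26, 2-alkyl-1,3,5-trimethoxybenzene with the same side chain | CC(C)C[C@@H](c1c(OC)cc(OC)cc1OC)[C@H]1CC[C@@](C)(O)[C@H]2C[C@@H](C(C)(C)O)CC[C@]12C | intermediate
28 | 4,6-dibromo derivative of 27 | CC(C)C[C@@H](c1c(OC)c(Br)c(OC)c(Br)c1OC)[C@H]1CC[C@@](C)(O)[C@H]2C[C@@H](C(C)(C)O)CC[C@]12C | intermediate
29 | dilithiated arene, 4,6-dilithio derivative of 27 as its bis(lithium alkoxide) | CC(C)C[C@@H](c1c(OC)c([Li])c(OC)c([Li])c1OC)[C@H]1CC[C@@](C)(O[Li])[C@H]2C[C@@H](C(C)(C)O[Li])CC[C@]12C | intermediate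
30 | 5-alkyl-2,4,6-trimethoxybenzene-1,3-dicarbaldehyde with the side chain of 26 | CC(C)C[C@@H](c1c(OC)c(C=O)c(OC)c(C=O)c1OC)[C@H]1CC[C@@](C)(O)[C@H]2C[C@@H](C(C)(C)O)CC[C@]12C | intermediate
31 | 5-{(1R)-1-[(1R,4R,4aS,6S,8aR)-4-hydroxy-6-(2-hydroxypropan-2-yl)-4,8a-dimethyldecahydronaphthalen-1-yl]-3-methylbutyl}-2,4,6-trihydroxybenzene-1,3-dicarbaldehyde | CC(C)C[C@@H](c1c(O)c(C=O)c(O)c(C=O)c1O)[C@H]1CC[C@@](C)(O)[C@H]2C[C@@H](C(C)(C)O)CC[C@]12C | target

## Step count and least certain steps

Total: 18 steps. Longest linear sequence: 16 steps (steps 1 to 3 and 6 to 18); the acceptor branch (steps 4 and 5) joins at step 6.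

**Step 6 (key step).** The most likely failure is incomplete control of C1: the Michael addition may show poor topicity, and the ester-bearing carbon may epimerise under methoxide. In the enone the ester syn to the methyl is not clearly the more stable epimer, so equilibration cannot be trusted to correct this. Oligomerisation of the doubly activated acceptor would lower the yield further. Fallback, setting out from 12 obtained together with its C1 epimer: the mixture is dehydrogenated between C1 and C2 (2-iodoxybenzoic acid, DMSO, 70 °C) to the cross-conjugated dienone methyl 1,1,3a,7-tetramethyl-6-oxo-1a,2,3,3a,6,7b-hexahydro-1H-cyclopropa[a]naphthalene-4-carboxylate F1, in which C1 is no longer a stereocentre. The electron-poor C1=C2 bond alone is then hydrogenated (H2, RhCl(PPh3)3, benzene) from the face away from the angular methyl and the cyclopropane, which returns 12 with the ester syn to the methyl.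

**Step 14.** Three things may go wrong: sluggish ortho-hydroxyalkylation of the hindered, α-branched aldehyde; reduction of the quinone methide by β-hydride transfer from the branched Grignard reagent, or its tautomerisation to a styrene; and insufficient facial selectivity at the benzylic carbon, which rests on a single allylic strain element. Fallback, setting out from 21: 2,4,6-trimethoxyphenyllithium F2 (from 1,3,5-trimethoxybenzene and n-BuLi; three equivalents, two being consumed by the carbinols) adds to the aldehyde to give the benzylic alcohol F3. Ionisation of this doubly ortho-methoxy-stabilised carbinol with BF3·OEt2 at −78 °C in the presence of trimethyl(2-methylallyl)silane gives the methallyl compound F4, by attack anti to C10 under the same allylic strain control and without any hydride donor. Hydrogenation (H2, Pd/C, EtOAc) of the 1,1-disubstituted alkene gives 27, so step 15 is no longer needed.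

**Step 9.** The Mitsunobu displacement at the hindered allylic alcohol, flanked by the methyl-substituted alkene carbon, may give elimination to a diene instead of substitution. Any C3 epimer carried over from step 8 would be converted into the cis-fused isomer. Fallback, setting out from 13: Li in NH3–THF at −78 °C reduces the enone with axial protonation at C5 to the trans-fused lithium enolate F5, which is trapped in the same flask with N-phenylbis(trifluoromethanesulfonimide) as the enol triflate F6. Reduction of the triflate (Pd(OAc)2, PPh3, Bu3N, HCO2H, DMF, 60 °C) gives 17.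

**Step 17.** The second bromine–lithium exchange on an arene that already carries one carbanion and two alkoxides may be incomplete, which would lead to monoaldehyde and protodebrominated material. Fallback, setting out from 28: double Suzuki–Miyaura coupling with CH2=CHBF3K (Pd(OAc)2, SPhos, Cs2CO3, THF–H2O, 70 °C) gives the divinyl arene F7, and oxidative cleavage of both vinyl groups (OsO4 cat., NaIO4, 2,6-lutidine, dioxane–H2O) gives 30.

**Step 18.** Cleavage of the last methyl ether is slowed by the phenoxides already formed, and the forcing conditions then needed may allow thiolate attack on the aldehydes or decomposition of the electron-rich product. Fallback, setting out from 21: steps 14 to 17 are run with 3,5-bis(benzyloxy)phenol in place of 22 and benzyl bromide in place of iodomethane. This gives in turn the 2-alkyl-3,5-bis(benzyloxy)phenol F8, the tris(benzyl ether) F9, its 4,6-dibromide F10 and the tris(benzyloxy) dialdehyde F11. Hydrogenolysis (H2, Pd/C, EtOAc, rt) then removes the three benzyl groups under neutral conditions and gives 31.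

## Further compounds

F1 | step 6 | methyl 1,1,3a,7-tetramethyl-6-oxo-1a,2,3,3a,6,7b-hexahydro-1H-cyclopropa[a]naphthalene-4-carboxylate | COC(=O)C1=CC(=O)C(C)=C2[C@@H]3[C@@H](C3(C)C)CC[C@]12C
F2 | step 14 | 2,4,6-trimethoxyphenyllithium | [Li]c1c(OC)cc(OC)cc1OC
F3 | step 14 | benzylic alcohol, (2,4,6-trimethoxyphenyl)(decalinyl)methanol from 21 (carbinol centre not controlled) | COc1cc(OC)c(C(O)[C@H]2CC[C@@](C)(O)[C@H]3C[C@@H](C(C)(C)O)CC[C@]23C)c(OC)c1
F4 | step 14 | methallyl compound, 27 with 2-methylprop-2-enyl in place of isobutyl | CC(=C)C[C@@H](c1c(OC)cc(OC)cc1OC)[C@H]1CC[C@@](C)(O)[C@H]2C[C@@H](C(C)(C)O)CC[C@]12C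
F5 | step 9 | trans-fused lithium C3–C4 enolate of the reduced enone (lithium alkoxide at C11) | COC(=O)[C@H]1CC(O[Li])=C(C)[C@H]2C[C@@H](C(C)(C)O[Li])CC[C@]12C
F6 | step 9 | enol triflate, 17 with trifluoromethanesulfonyloxy on C3 | COC(=O)[C@H]1CC(OS(=O)(=O)C(F)(F)F)=C(C)[C@H]2C[C@@H](C(C)(C)O)CC[C@]12C
F7 | step 17 | divinyl arene, 28 with vinyl in place of each bromine | CC(C)C[C@@H](c1c(OC)c(C=C)c(OC)c(C=C)c1OC)[C@H]1CC[C@@](C)(O)[C@H]2C[C@@H](C(C)(C)O)CC[C@]12C
F8 | step 18 | 2-alkyl-3,5-bis(benzyloxy)phenol with the side chain of 26 | CC(C)C[C@@H](c1c(O)cc(OCc2ccccc2)cc1OCc1ccccc1)[C@H]1CC[C@@](C)(O)[C@H]2C[C@@H](C(C)(C)O)CC[C@]12C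
F9 | step 18 | 2-alkyl-1,3,5-tris(benzyloxy)benzene | CC(C)C[C@@H](c1c(OCc2ccccc2)cc(OCc2ccccc2)cc1OCc1ccccc1)[C@H]1CC[C@@](C)(O)[C@H]2C[C@@H](C(C)(C)O)CC[C@]12C
F10 | step 18 | 4,6-dibromo derivative of F9 | CC(C)C[C@@H](c1c(OCc2ccccc2)c(Br)c(OCc2ccccc2)c(Br)c1OCc1ccccc1)[C@H]1CC[C@@](C)(O)[C@H]2C[C@@H](C(C)(C)O)CC[C@]12C
F11 | step 18 | 5-alkyl-2,4,6-tris(benzyloxy)benzene-1,3-dicarbaldehyde | CC(C)C[C@@H](c1c(OCc2ccccc2)c(C=O)c(OCc2ccccc2)c(C=O)c1OCc1ccccc1)[C@H]1CC[C@@](C)(O)[C@H]2C[C@@H](C(C)(C)O)CC[C@]12C
A1 | alternative 1 | 2-alkyl-3,5-dimethoxyphenol with the complete carbon skeleton (same structure as 26) | CC(C)C[C@@H](c1c(O)cc(OC)cc1OC)[C@H]1CC[C@@](C)(O)[C@H]2C[C@@H](C(C)(C)O)CC[C@]12C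
A2 | alternative 1 | eudesmane C1 aldehyde (same structure as 21) | O=C[C@H]1CC[C@@](C)(O)[C@H]2C[C@@H](C(C)(C)O)CC[C@]12C
A3 | alternative 2 | trans-decalin with axial C4 carbinol, C7 methyl ester, C8=C9 alkene and C1 benzyloxymethyl group | c1ccccc1COC[C@H]1CC[C@@](C)(O)[C@H]2C[C@@H](C(=O)OC)C=C[C@]12C
A4 | alternative 2 | acyclic methyl ketone with (E)-trisubstituted alkene and (Z)-vinylsilane | CC(=O)CC[C@H](COCc1ccccc1)/C(C)=C/C[C@@H](C(=O)OC)/C=C\[Si](C)(C)C
A5 | alternative 3 | 2-alkyl-5-ethoxy-3-(triisopropylsilyloxy)phenol with two free ring positions | CC(C)C[C@@H](c1c(O[Si](C(C)C)(C(C)C)C(C)C)cc(OCC)cc1O)[C@H]1CC[C@@](C)(O[Si](CC)(CC)CC)[C@H]2C[C@@H](C(C)(C)O[Si](CC)(CC)CC)CC[C@]12C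
A6 | alternative 3 | side-chain siloxyalkyne | CC(C)C[C@@H](C#CO[Si](C(C)C)(C(C)C)C(C)C)[C@H]1CC[C@@](C)(O[Si](CC)(CC)CC)[C@H]2C[C@@H](C(C)(C)O[Si](CC)(CC)CC)CC[C@]12C
A7 | alternative 3 | 3-ethoxycyclobut-2-en-1-one | CCOC1=CC(=O)C1
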